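**Plan**

- Retrosynthesis: the two alkene–methyl bonds C3'–CH3 and C3''–CH3 are cut first, which returns both E-alkenes to the alkynes of a diynediol benzoic acid. The two ArCH2–C(sp) bonds are cut next, giving a bis(bromomethyl)anisate and two terminal alkynes. The chiral alkyne is cut at C5'–C6' (epoxide opening) and at its C≡C bond (one-carbon homologation of an aldehyde).
- Enabling feature: each arm is an Ar–CH2–CH=C(CH3)–C(OH) unit, with the methyl on the alkene carbon bonded to the hydroxyl-bearing carbon (C3'/C4' and C3''/C4'') and the arene methylene trans to that carbinol carbon. Anti addition of CH3 and H across a 4-aryl-2-alkyn-1-ol gives exactly this, because the hydroxyl oxygen can hold magnesium on the far alkyne carbon in a five-membered O–C–C=C–Mg chelate. The benzene ring is the only ring and is bought; no ring is formed.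
- Forward: both benzylic methyls of the anisate are brominated; the achiral four-carbon alkyne is joined first (monoalkynylation with the dibromide in excess), the chiral eight-carbon alkyne second. Desilylation and saponification give the diynediol acid, and a twofold CuI-catalysed methylmagnesiation completes the skeleton in the last step.
- Stereochemistry: C4' (R) is C2 of (S)-glycidol and takes part in no bond-making or bond-breaking event. Both E geometries arise in the last step from anti carbometalation and retentive protonation.

Key step: step 12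

Remark: primed locants count along the eight-carbon arm and doubly primed locants along the four-carbon arm, each from the benzylic carbon; the bromomagnesium benzoate formed in step 12 is assumed to be inert to MeMgBr at room temperature.

**Route**

Step 1
Reactants: 1 4-hydroxy-3,5-dimethylbenzoic acid
Product: 2 methyl 4-methoxy-3,5-dimethylbenzoate
Conditions: MeI (3 equiv), K2CO3, DMF, 40 °C
Reagents that add atoms: iodomethane, CI
Why: Williamson etherification of the phenoxide and O-alkylation of the carboxylate take place in one operation, since the flanking methyl groups do not block O-methylation of a 2,6-dimethylphenoxide.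

Step 2
Reactants: 2 methyl 4-methoxy-3,5-dimethylbenzoate
Product: 3 methyl 3,5-bis(bromomethyl)-4-methoxybenzoate
Conditions: NBS (2.1 equiv), AIBN (cat.), PhCF3, 85 °C
Reagents that add atoms: N-bromosuccinimide, O=C1CCC(=O)N1Br
Why: Wohl–Ziegler radical bromination should take one hydrogen from each benzylic methyl group, the free ring positions being deactivated by the ortho ester and the limited NBS charge holding back benzal bromide formation.

Step 3
Reactants: 3 methyl 3,5-bis(bromomethyl)-4-methoxybenzoate (3 equiv); 4 tert-butyldimethyl(prop-2-yn-1-yloxy)silane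
Product: 5 methyl 3-(bromomethyl)-5-[4-(tert-butyldimethylsilyloxy)but-2-yn-1-yl]-4-methoxybenzoate
Conditions: CuI (50 mol %), Cs2CO3, MeCN, rt → 40 °C, Ar
Reagents that add atoms: none
Why: This is the copper-mediated sp–sp3 coupling of a terminal alkyne with a benzylic bromide (alkylation of the copper acetylide); the two bromomethyl groups react independently, so a threefold excess of 3 should make monoalkynylation dominant, and unreacted 3 should be recoverable by chromatography.

Step 4
Reactants: 6 (S)-glycidol; 7 2-methylprop-1-en-1-ylmagnesium bromide (3 equiv, 0.5 M in THF)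
Product: 9 (2R)-6-methylhept-5-ene-1,2-diol, via bromomagnesium alkoxide of (S)-glycidol 8 (not isolated)
Conditions: CuI (10 mol %), THF, −40 → 0 °C; aq NH4Cl
Reagents that add atoms: none
Why: CuI-catalysed SN2 opening of a terminal epoxide by an alkenyl Grignard reagent occurs at the unsubstituted carbon after the first equivalent of 7 has deprotonated the hydroxyl group; the stereocentre is not touched, so the spatial arrangement of 6 is carried into 9 (the descriptor becomes R only through the priority change).

Step 5
Reactants: 9 (2R)-6-methylhept-5-ene-1,2-diol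
Product: 10 (2R)-1,2-bis(tert-butyldimethylsilyloxy)-6-methylhept-5-ene
Conditions: TBSCl (2.5 equiv), imidazole, DMF, rt
Reagents that add atoms: tert-butyldimethylsilyl chloride, CC(C)(C)[Si](C)(C)Cl
Why: Imidazole-promoted silylation covers the primary and the secondary hydroxyl group under standard conditions without touching the stereocentre.

Step 6
Reactants: 10 (2R)-1,2-bis(tert-butyldimethylsilyloxy)-6-methylhept-5-ene
Product: 11 (2R)-2-(tert-butyldimethylsilyloxy)-6-methylhept-5-en-1-ol
Conditions: HF·pyridine, pyridine, THF, 0 °C
Reagents that add atoms: none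
Why: Buffered HF·pyridine cleaves the unhindered primary silyl ether much faster than the secondary one (selective desilylation), and no silyl migration is expected under these non-basic conditions.

Step 7
Reactants: 11 (2R)-2-(tert-butyldimethylsilyloxy)-6-methylhept-5-en-1-ol
Product: 12 (2R)-2-(tert-butyldimethylsilyloxy)-6-methylhept-5-enal
Conditions: Dess–Martin periodinane, CH2Cl2, 0 °C → rt
Reagents that add atoms: none
Why: Dess–Martin oxidation stops at the aldehyde and works without base, so the α-silyloxy stereocentre and the trisubstituted alkene should survive.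

Step 8
Reactants: 12 (2R)-2-(tert-butyldimethylsilyloxy)-6-methylhept-5-enal
Product: 13 (3R)-3-(tert-butyldimethylsilyloxy)-6-methylhept-5-en-1-yne
Conditions: dimethyl (1-diazo-2-oxopropyl)phosphonate, K2CO3, MeOH, 0 °C → rt
Reagents that add atoms: dimethyl (1-diazo-2-oxopropyl)phosphonate, COP(=O)(OC)C(=[N+]=[N-])C(C)=O
Why: In the Ohira–Bestmann variant of the Seyferth–Gilbert homologation, methanolysis of the reagent gives the diazomethylphosphonate anion, which adds to the aldehyde and, after loss of phosphate and N2, gives the terminal alkyne by a 1,2-hydrogen shift; α-silyloxy aldehydes normally pass through this mild carbonate protocol without epimerisation.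

Step 9
Reactants: 5 methyl 3-(bromomethyl)-5-[4-(tert-butyldimethylsilyloxy)but-2-yn-1-yl]-4-methoxybenzoate; 13 (3R)-3-(tert-butyldimethylsilyloxy)-6-methylhept-5-en-1-yne (1.1 equiv)
Product: 14 methyl 3-[4-(tert-butyldimethylsilyloxy)but-2-yn-1-yl]-5-[(4R)-4-(tert-butyldimethylsilyloxy)-7-methyloct-6-en-2-yn-1-yl]-4-methoxybenzoate
Conditions: CuI (50 mol %), Cs2CO3, MeCN, rt → 40 °C, Ar
Reagents that add atoms: none
Why: The same copper-mediated coupling of a benzylic bromide with a terminal alkyne as in step 3 forms the second ArCH2–C(sp) bond, the silyl ether preventing O-benzylation and the propargylic stereocentre remaining a spectator.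

Step 10
Reactants: 14 methyl 3-[4-(tert-butyldimethylsilyloxy)but-2-yn-1-yl]-5-[(4R)-4-(tert-butyldimethylsilyloxy)-7-methyloct-6-en-2-yn-1-yl]-4-methoxybenzoate
Product: 15 methyl 3-(4-hydroxybut-2-yn-1-yl)-5-[(4R)-4-hydroxy-7-methyloct-6-en-2-yn-1-yl]-4-methoxybenzoate
Conditions: HF·pyridine, pyridine, THF, 0 °C → rt
Reagents that add atoms: none
Why: Fluoride-driven desilylation removes both silyl ethers in one operation, and the buffered, non-basic medium should avoid propargyl-to-allene isomerisation of the ArCH2–C≡C units while leaving the ester and the alkene alone.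

Step 11
Reactants: 15 methyl 3-(4-hydroxybut-2-yn-1-yl)-5-[(4R)-4-hydroxy-7-methyloct-6-en-2-yn-1-yl]-4-methoxybenzoate
Product: 16 3-(4-hydroxybut-2-yn-1-yl)-5-[(4R)-4-hydroxy-7-methyloct-6-en-2-yn-1-yl]-4-methoxybenzoic acid
Conditions: LiOH·H2O, THF/MeOH/H2O, 0 °C → rt; then 1 M HCl to pH 3
Reagents that add atoms: lithium hydroxide, [Li+].[OH-]
Why: Saponification of an unhindered methyl benzoate (acyl–oxygen cleavage by hydroxide) is fast at or below room temperature, which should keep the exposure of the benzylic propargylic methylenes to base short, and acidification gives the free acid.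

Step 12
Reactants: 16 3-(4-hydroxybut-2-yn-1-yl)-5-[(4R)-4-hydroxy-7-methyloct-6-en-2-yn-1-yl]-4-methoxybenzoic acid
Product: 19 3-[(2E,4R)-4-hydroxy-3,7-dimethylocta-2,6-dien-1-yl]-5-[(2E)-4-hydroxy-3-methylbut-2-en-1-yl]-4-methoxybenzoic acid, via tris(bromomagnesium) salt of the diynediol acid 17 (not isolated), via bis(oxamagnesacycle) dialkenylmagnesium chelate 18 (not isolated)
Conditions: MeMgBr (10 equiv), CuI (30 mol %), THF/Et2O, 0 °C → rt; aq NH4Cl, then 0.5 M HCl to pH 3, 0 °C
Reagents that add atoms: methylmagnesium bromide, C[Mg]Br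
Why: MeMgBr first converts 16 into the tris(bromomagnesium) salt 17, whose carboxylate is a poor electrophile and is expected to outlast the excess reagent. With CuI, a methylcopper–magnesium species then adds across each alkyne with net anti selectivity: methyl goes to the alkyne carbon next to the carbinol (C3' and C3'') and the metal ends on the benzylic-side carbon (C2' and C2''), held cis to the carbinol carbon by the alkoxide in a five-membered O–C–C=C–Mg chelate (18). The closest known reaction type is the CuI-catalysed anti-carbomagnesiation of 2-alkyn-1-ols to (E)-2-substituted allylic alcohols, run here on two such units in one flask. No ring of the product is closed and no stereocentre is created; protonolysis of the two C–Mg bonds on work-up occurs with retention, so each arene methylene ends trans to its carbinol carbon (both alkenes E) and C4' keeps its R configuration. The step needs methyl delivery to the proximal carbon and anti geometry at both alkynes, and chemoselectivity over the carboxylate and the isolated trisubstituted alkene; the first two follow from chelation by the neighbouring alkoxide, which works the same way in both arms whatever the aryl group, and the last from the low reactivity of a magnesium carboxylate and an unactivated alkene toward the reagent.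

**Compound list**

1 | 4-hydroxy-3,5-dimethylbenzoic acid | Cc1cc(C(=O)O)cc(C)c1O | starting material
2 | methyl 4-methoxy-3,5-dimethylbenzoate | COC(=O)c1cc(C)c(OC)c(C)c1 | intermediate
3 | methyl 3,5-bis(bromomethyl)-4-methoxybenzoate | COC(=O)c1cc(CBr)c(OC)c(CBr)c1 | intermediate
4 | tert-butyldimethyl(prop-2-yn-1-yloxy)silane | C#CCO[Si](C)(C)C(C)(C)C | starting material
5 | methyl 3-(bromomethyl)-5-[4-(tert-butyldimethylsilyloxy)but-2-yn-1-yl]-4-methoxybenzoate | COC(=O)c1cc(CBr)c(OC)c(CC#CCO[Si](C)(C)C(C)(C)C)c1 | intermediate
6 | (S)-glycidol, (2S)-oxiran-2-ylmethanol | OC[C@H]1CO1 | starting material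
7 | 2-methylprop-1-en-1-ylmagnesium bromide | CC(C)=C[Mg]Br | starting material
8 | bromomagnesium alkoxide of (S)-glycidol | Br[Mg]OC[C@H]1CO1 | intermediate
9 | (2R)-6-methylhept-5-ene-1,2-diol | OC[C@H](O)CC=C(C)C | intermediate
10 | (2R)-1,2-bis(tert-butyldimethylsilyloxy)-6-methylhept-5-ene | CC(C)(C)[Si](C)(C)OC[C@H](O[Si](C)(C)C(C)(C)C)CC=C(C)C | intermediate
11 | (2R)-2-(tert-butyldimethylsilyloxy)-6-methylhept-5-en-1-ol | OC[C@H](O[Si](C)(C)C(C)(C)C)CC=C(C)C | intermediate
12 | (2R)-2-(tert-butyldimethylsilyloxy)-6-methylhept-5-enal | O=C[C@H](O[Si](C)(C)C(C)(C)C)CC=C(C)C | intermediate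
13 | (3R)-3-(tert-butyldimethylsilyloxy)-6-methylhept-5-en-1-yne | C#C[C@H](O[Si](C)(C)C(C)(C)C)CC=C(C)C | intermediate
14 | methyl 3-[4-(tert-butyldimethylsilyloxy)but-2-yn-1-yl]-5-[(4R)-4-(tert-butyldimethylsilyloxy)-7-methyloct-6-en-2-yn-1-yl]-4-methoxybenzoate | COC(=O)c1cc(CC#CCO[Si](C)(C)C(C)(C)C)c(OC)c(CC#C[C@H](O[Si](C)(C)C(C)(C)C)CC=C(C)C)c1 | intermediate
15 | methyl 3-(4-hydroxybut-2-yn-1-yl)-5-[(4R)-4-hydroxy-7-methyloct-6-en-2-yn-1-yl]-4-methoxybenzoate | COC(=O)c1cc(CC#CCO)c(OC)c(CC#C[C@H](O)CC=C(C)C)c1 | intermediate
16 | 3-(4-hydroxybut-2-yn-1-yl)-5-[(4R)-4-hydroxy-7-methyloct-6-en-2-yn-1-yl]-4-methoxybenzoic acid | COc1c(CC#CCO)cc(C(=O)O)cc1CC#C[C@H](O)CC=C(C)C | intermediate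
17 | tris(bromomagnesium) salt of 16 (two alkoxides and the carboxylate) | COc1c(CC#CCO[Mg]Br)cc(C(=O)O[Mg]Br)cc1CC#C[C@H](O[Mg]Br)CC=C(C)C | intermediate
18 | bis(oxamagnesacycle) dialkenylmagnesium chelate of the bromomagnesium benzoate (methyl on C3' and C3'', magnesium on C2' and C2'') | COc1c(CC2=C(C)CO[Mg]2)cc(C(=O)O[Mg]Br)cc1CC3=C(C)[C@@H](CC=C(C)C)O[Mg]3 | intermediate
19 | 3-[(2E,4R)-4-hydroxy-3,7-dimethylocta-2,6-dien-1-yl]-5-[(2E)-4-hydroxy-3-methylbut-2-en-1-yl]-4-methoxybenzoic acid | COc1c(C/C=C(\C)CO)cc(C(=O)O)cc1C/C=C(\C)[C@H](O)CC=C(C)C | target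

**Step count**

Total: 12 steps. Longest linear sequence: 9 steps (steps 4 to 8, then 9 to 12).

**Steps most likely to fail**

Step 12. The tris-magnesium salt may come out of solution, so that the second methylmagnesiation, at the more hindered secondary-carbinol arm, stalls. Forcing the reaction may let MeMgBr begin to add to the carboxylate or erode the proximal regiochemistry. The fallback sets out from ester 15 and comes back at target 19. Hydroxyl-directed ruthenium-catalysed trans-hydrostannation (Bu3SnH, [Cp*RuCl]4, CH2Cl2, rt) should place tin on the carbon next to each carbinol and hydrogen anti on the benzylic-side carbon. This would give methyl 3-[(2Z)-4-hydroxy-3-(tributylstannyl)but-2-en-1-yl]-5-[(2Z,4R)-4-hydroxy-7-methyl-3-(tributylstannyl)octa-2,6-dien-1-yl]-4-methoxybenzoate F1. Stille-type C-methylation with retention (MeI, Pd(PPh3)4, copper thiophene-2-carboxylate Cu(O2CC4H3S), [Ph2PO2][NBu4], DMF) would then give methyl 3-[(2E,4R)-4-hydroxy-3,7-dimethylocta-2,6-dien-1-yl]-5-[(2E)-4-hydroxy-3-methylbut-2-en-1-yl]-4-methoxybenzoate F2. Saponification of F2 with LiOH in THF/MeOH/H2O, followed by mild acidification, gives 19; at that stage no propargylic methylene is left to isomerise.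

Step 9. The copper acetylide of the α-branched silyloxy alkyne may be alkylated only slowly. That leaves room for oxidative alkyne homocoupling and for carbonate-induced isomerisation of the product's ArCH2–C≡C unit to an aryl allene. The fallback sets out from alkyne 13 and bromide 5 and comes back at 14, replacing the copper/carbonate coupling by a base-free Negishi cross-coupling. Deprotonation of 13 with n-BuLi (THF, −78 °C) gives lithium (3R)-3-(tert-butyldimethylsilyloxy)-6-methylhept-5-en-1-yn-1-ide F3. Transmetalation with ZnBr2 gives bromo[(3R)-3-(tert-butyldimethylsilyloxy)-6-methylhept-5-en-1-yn-1-yl]zinc F4. F4 is then coupled with 5 under PdCl2(DPEphos) catalysis in THF at rt, conditions under which the methyl ester is not attacked.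

Step 11. Hydroxide may deprotonate the ArCH2–C≡C methylenes, which are both benzylic and propargylic, and isomerise the alkynes to allenes or conjugated aryl alkynes in competition with ester cleavage. The fallback sets out from the silylated ester 14 and comes back at acid 16, moving the ester cleavage ahead of desilylation and avoiding hydroxide altogether. Trimethyltin hydroxide (Me3SnOH, 1,2-dichloroethane, 70 °C) cleaves the methyl ester under neutral conditions by tin-assisted acyl transfer. This gives 3-[4-(tert-butyldimethylsilyloxy)but-2-yn-1-yl]-5-[(4R)-4-(tert-butyldimethylsilyloxy)-7-methyloct-6-en-2-yn-1-yl]-4-methoxybenzoic acid F5. Buffered HF·pyridine in THF then removes both silyl ethers to give 16.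

Further compounds
F1 | step 12 | methyl 3-[(2Z)-4-hydroxy-3-(tributylstannyl)but-2-en-1-yl]-5-[(2Z,4R)-4-hydroxy-7-methyl-3-(tributylstannyl)octa-2,6-dien-1-yl]-4-methoxybenzoate | COC(=O)c1cc(C/C=C(\[Sn](CCCC)(CCCC)CCCC)CO)c(OC)c(C/C=C(\[Sn](CCCC)(CCCC)CCCC)[C@H](O)CC=C(C)C)c1
F2 | step 12 | methyl 3-[(2E,4R)-4-hydroxy-3,7-dimethylocta-2,6-dien-1-yl]-5-[(2E)-4-hydroxy-3-methylbut-2-en-1-yl]-4-methoxybenzoate | COC(=O)c1cc(C/C=C(\C)CO)c(OC)c(C/C=C(\C)[C@H](O)CC=C(C)C)c1
F3 | step 9 | lithium (3R)-3-(tert-butyldimethylsilyloxy)-6-methylhept-5-en-1-yn-1-ide | [Li]C#C[C@H](O[Si](C)(C)C(C)(C)C)CC=C(C)C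
F4 | step 9 | bromo[(3R)-3-(tert-butyldimethylsilyloxy)-6-methylhept-5-en-1-yn-1-yl]zinc | Br[Zn]C#C[C@H](O[Si](C)(C)C(C)(C)C)CC=C(C)C
F5 | step 11 | 3-[4-(tert-butyldimethylsilyloxy)but-2-yn-1-yl]-5-[(4R)-4-(tert-butyldimethylsilyloxy)-7-methyloct-6-en-2-yn-1-yl]-4-methoxybenzoic acid | COc1c(CC#CCO[Si](C)(C)C(C)(C)C)cc(C(=O)O)cc1CC#C[C@H](O[Si](C)(C)C(C)(C)C)CC=C(C)C
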